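**Retrosynthetic overview**
- The prenyl group is placed last: the target comes from an aromatic Claisen rearrangement of the ring A 1,1-dimethylallyl ether of the complete (S)-α-hydroxy ketone.
- The Cα–CH2 bond and the only stereocentre are made together: a chiral zinc enolate of the ring A 2-hydroxy-1-aryl-ethanone adds to the parent p-quinone methide, released in the flask by dearomatising a ring B phenol sulfone.
- The hydroxy ketone donor comes from the ring A aldehyde and formaldehyde (carbene-catalysed hydroxymethylation); the aldehyde ether comes from 4-hydroxy-2-methoxybenzaldehyde and 3-chloro-3-methylbut-1-yne (etherification, semihydrogenation).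
- The quinone methide precursor comes from 4-hydroxybenzyl alcohol and a sulfinate.
- No ring is formed: both benzene rings are bought. Ring B is dearomatised and rearomatised in the key step, ring A in the last step.

Assumption: the zinc/linked-BINOL enolate reacts through the same face as in its known Michael and aldol reactions ((S,S)-ligand gives 2R, recalled from memory), so the (R,R)-ligand is specified for the (S)-target; if the sense is reversed, the other ligand enantiomer is used.

**Route**

Step 1
Reactants: 1 4-hydroxy-2-methoxybenzaldehyde; 2 3-chloro-3-methylbut-1-yne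
Product: 3 2-methoxy-4-[(2-methylbut-3-yn-2-yl)oxy]benzaldehyde
Conditions: CuCl2·2H2O (1 mol %), DBU (1.5 equiv), MeCN, 0 °C → rt
Reagents that add atoms: none
Why: Copper-catalysed propargylic etherification (Godfrey type): the copper-activated tertiary propargyl chloride is captured at oxygen by the DBU phenoxide, which works well for acidic formyl-substituted phenols and leaves the aldehyde alone.

Step 2
Reactants: 3 2-methoxy-4-[(2-methylbut-3-yn-2-yl)oxy]benzaldehyde
Product: 4 2-methoxy-4-[(2-methylbut-3-en-2-yl)oxy]benzaldehyde
Conditions: H2 (1 atm), Pd/CaCO3 poisoned with Pb(OAc)2 (Lindlar catalyst), quinoline, EtOAc, rt, stopped after 1 equiv H2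
Reagents that add atoms: none
Why: Lindlar semihydrogenation stops at the terminal alkene and touches neither the aldehyde nor the tertiary C–O bond, giving the 1,1-dimethylallyl ether that serves as phenol protection and as latent prenyl group.

Step 3
Reactants: 4 2-methoxy-4-[(2-methylbut-3-en-2-yl)oxy]benzaldehyde; 5 paraformaldehyde
Product: 6 2-hydroxy-1-{2-methoxy-4-[(2-methylbut-3-en-2-yl)oxy]phenyl}ethan-1-one
Conditions: 5 (2 equiv CH2O), 3-(2,4,6-trimethylphenyl)-4,5-dimethylthiazol-3-ium perchlorate (10 mol %), iPr2NEt (10 mol %), THF, 60 °C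
Reagents that add atoms: none
Why: Thiazolylidene-catalysed cross-acyloin reaction (hydroxymethylation): the Breslow intermediate of the aryl aldehyde adds to formaldehyde, by far the better acceptor, so the 2-hydroxy-1-aryl-ethanone forms selectively; 60 °C is well below the Claisen threshold of the ether and no stereocentre is formed.

Step 4
Reactants: 7 4-hydroxybenzyl alcohol
Product: 8 4-[(4-methylbenzenesulfonyl)methyl]phenol
Conditions: TolSO2Na (1.3 equiv), HCO2H/H2O (1:1), rt
Reagents that add atoms: sodium 4-methylbenzenesulfinate, Cc1ccc(cc1)S(=O)[O-].[Na+]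
Why: SN1 substitution through the p-hydroxybenzyl cation (protonated quinone methide), trapped at sulfur by the soft sulfinate, gives a bench-stable sulfone that releases the quinone methide only on deprotonation.

Step 5
Reactants: 6 2-hydroxy-1-{2-methoxy-4-[(2-methylbut-3-en-2-yl)oxy]phenyl}ethan-1-one (1.5 equiv); 8 4-[(4-methylbenzenesulfonyl)methyl]phenol (1.0 equiv)
Product: 10 (2S)-2-hydroxy-3-(4-hydroxyphenyl)-1-{2-methoxy-4-[(2-methylbut-3-en-2-yl)oxy]phenyl}propan-1-one, via p-quinone methide 9 (not isolated)
Conditions: Et2Zn (20 mol %), (R,R)-3,3''-[oxybis(methylene)]bis(1,1'-bi-2-naphthol) [(R,R)-linked-BINOL] (10 mol %), MS 3 Å, iPr2NEt (1.1 equiv), THF, −20 → 0 °C, 8 added by syringe pump over 8 h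
Reagents that add atoms: none
Why: Proposed new method: iPr2NEt (relayed by the zinc aryloxides) deprotonates phenol 8 and 1,6-elimination of sulfinate dearomatises it to p-quinone methide 9 at low stationary concentration; 6 sits on the chiral zinc cluster as its chelated zinc enediolate (the 2-OMe group is the extra donor, as in the parent 2-hydroxy-2'-methoxyacetophenone donors) and attacks the exocyclic CH2 of 9 through carbon with rearomatisation as driving force; the (S)-centre is set by the ligand-shielded enolate face alone because the electrophilic carbon is not prochiral, and the zinc phenoxide of 10 is protonated by the next molecule of 6 to turn the catalyst over; closest known reactions are the direct zinc/linked-BINOL Michael addition of 2-hydroxy-2'-methoxyacetophenone to vinyl ketones and base-triggered 1,6-additions of enolates to quinone methides released from hydroxybenzyl sulfones.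

Step 6
Reactants: 10 (2S)-2-hydroxy-3-(4-hydroxyphenyl)-1-{2-methoxy-4-[(2-methylbut-3-en-2-yl)oxy]phenyl}propan-1-one
Product: 12 Lespeflorin C3 = (2S)-2-hydroxy-1-[4-hydroxy-2-methoxy-5-(3-methylbut-2-en-1-yl)phenyl]-3-(4-hydroxyphenyl)propan-1-one, via ortho-dienone 11 (not isolated)
Conditions: PhCl (degassed), 125 °C, sealed tube, 6 h
Reagents that add atoms: none
Why: Aromatic Claisen rearrangement: the [3,3] shift delivers the CH2 terminus of the 1,1-dimethylallyl ether to C5 (ortho to the ether oxygen, para to OMe, less hindered than C3 between the two oxygens; without a chelated 2-OH there is no bias toward C3), and dienone 11 enolises to the phenol; the neutral thermal conditions do not enolise the ketone, so the (S)-carbinol is kept.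

**Compound list**

1 | 4-hydroxy-2-methoxybenzaldehyde | COc1cc(O)ccc1C=O | starting material
2 | 3-chloro-3-methylbut-1-yne | CC(C)(Cl)C#C | starting material
3 | 2-methoxy-4-[(2-methylbut-3-yn-2-yl)oxy]benzaldehyde | COc1cc(OC(C)(C)C#C)ccc1C=O | intermediate
4 | 2-methoxy-4-[(2-methylbut-3-en-2-yl)oxy]benzaldehyde | COc1cc(OC(C)(C)C=C)ccc1C=O | intermediate
5 | paraformaldehyde (formaldehyde source, monomer drawn) | C=O | starting material
6 | 2-hydroxy-1-{2-methoxy-4-[(2-methylbut-3-en-2-yl)oxy]phenyl}ethan-1-one | COc1cc(OC(C)(C)C=C)ccc1C(=O)CO | intermediate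
7 | 4-hydroxybenzyl alcohol | OCc1ccc(O)cc1 | starting material
8 | 4-[(4-methylbenzenesulfonyl)methyl]phenol | Cc1ccc(cc1)S(=O)(=O)Cc1ccc(O)cc1 | intermediate
9 | 4-methylidenecyclohexa-2,5-dien-1-one (p-quinone methide, not isolated) | C=C1C=CC(=O)C=C1 | intermediate
10 | (2S)-2-hydroxy-3-(4-hydroxyphenyl)-1-{2-methoxy-4-[(2-methylbut-3-en-2-yl)oxy]phenyl}propan-1-one | COc1cc(OC(C)(C)C=C)ccc1C(=O)[C@@H](O)Cc1ccc(O)cc1 | intermediate
11 | (2S)-2-hydroxy-3-(4-hydroxyphenyl)-1-[6-methoxy-3-(3-methylbut-2-en-1-yl)-4-oxocyclohexa-1,5-dien-1-yl]propan-1-one (ortho-dienone, ring carbon 3 unassigned, not isolated) | COC1=CC(=O)C(CC=C(C)C)C=C1C(=O)[C@@H](O)Cc1ccc(O)cc1 | intermediate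
12 | Lespeflorin C3, (2S)-2-hydroxy-1-[4-hydroxy-2-methoxy-5-(3-methylbut-2-en-1-yl)phenyl]-3-(4-hydroxyphenyl)propan-1-one | COc1cc(O)c(CC=C(C)C)cc1C(=O)[C@@H](O)Cc1ccc(O)cc1 | target

**Step count**

Total steps: 6. Longest linear sequence: 5 (steps 1, 2, 3, 5, 6); step 4 is a one-step side branch.

**Three steps most likely to fail**

1. Step 5 (asymmetric capture of the quinone methide). The risks are oligomerisation of 9, O-benzylation of the ligand naphthoxides or of the α-hydroxyl, and modest ee (10 may need recrystallisation). The fallback sets out from 6 and returns at 10. Condensation of 6 with 4-hydroxybenzaldehyde (pyrrolidine/AcOH, EtOH, 50 °C) gives 3-(4-hydroxyphenyl)-1-{2-methoxy-4-[(2-methylbut-3-en-2-yl)oxy]phenyl}propane-1,2-dione F1, largely as its enol. Asymmetric transfer hydrogenation (RuCl[(S,S)-TsDPEN](p-cymene), HCO2H/Et3N, 10 °C; catalyst enantiomer to be confirmed on a model) then reduces only the C2 carbonyl, the one not conjugated to the electron-rich ring A, and gives 10. The stereocentre then comes from hydride delivery to a ketone instead of from an enolate alkylation, and the terminal alkene is inert to the catalyst.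

2. Step 3 (hydroxymethylation). The aldehyde is electron-rich and ortho-substituted, so the Breslow intermediate forms slowly and formaldehyde self-condensation may compete. The fallback sets out from 4 and returns at 6. MeMgBr (THF, −78 °C) gives 1-{2-methoxy-4-[(2-methylbut-3-en-2-yl)oxy]phenyl}ethan-1-ol F2. Dess–Martin periodinane (CH2Cl2, NaHCO3) gives 1-{2-methoxy-4-[(2-methylbut-3-en-2-yl)oxy]phenyl}ethan-1-one F3. Its potassium enolate (KHMDS, THF, −78 °C) is hydroxylated with 3-phenyl-2-(phenylsulfonyl)oxaziridine to give 6. This replaces the umpolung of the aldehyde by a classical C1 addition followed by enolate oxidation.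

3. Step 6 (Claisen rearrangement). The risks are partial migration to C3 and loss of isoprene from the tertiary ether of an acidic phenol. The fallback sets out from 10 and returns at 12. Pd(PPh3)4/morpholine (THF, rt) removes the dimethylallyl group and gives (2S)-2-hydroxy-1-(4-hydroxy-2-methoxyphenyl)-3-(4-hydroxyphenyl)propan-1-one F4. NIS (1.0 equiv, MeCN, −20 °C) iodinates C5 of ring A, the position activated by both oxygen donors, and gives (2S)-2-hydroxy-1-(4-hydroxy-5-iodo-2-methoxyphenyl)-3-(4-hydroxyphenyl)propan-1-one F5. Stille coupling with tributyl(3-methylbut-2-en-1-yl)stannane (Pd(PPh3)4, DMF, 80 °C) gives 12. The prenyl position is then fixed by the halogen instead of by the sigmatropic shift.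

**Further compounds**

F1 | step 5 | 3-(4-hydroxyphenyl)-1-{2-methoxy-4-[(2-methylbut-3-en-2-yl)oxy]phenyl}propane-1,2-dione | COc1cc(OC(C)(C)C=C)ccc1C(=O)C(=O)Cc1ccc(O)cc1
F2 | step 3 | 1-{2-methoxy-4-[(2-methylbut-3-en-2-yl)oxy]phenyl}ethan-1-ol (racemic) | COc1cc(OC(C)(C)C=C)ccc1C(C)O
F3 | step 3 | 1-{2-methoxy-4-[(2-methylbut-3-en-2-yl)oxy]phenyl}ethan-1-one | COc1cc(OC(C)(C)C=C)ccc1C(C)=O
F4 | step 6 | (2S)-2-hydroxy-1-(4-hydroxy-2-methoxyphenyl)-3-(4-hydroxyphenyl)propan-1-one | COc1cc(O)ccc1C(=O)[C@@H](O)Cc1ccc(O)cc1
F5 | step 6 | (2S)-2-hydroxy-1-(4-hydroxy-5-iodo-2-methoxyphenyl)-3-(4-hydroxyphenyl)propan-1-one | COc1cc(O)c(I)cc1C(=O)[C@@H](O)Cc1ccc(O)cc1
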